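**Strategy**

The isoflavone is disconnected at O1–C8a and C4–C4a, so ring A arrives as a symmetric 4,5-bis(benzyloxy)benzyne and the rest as a formylated arylacetate. The feature exploited is that O1 and the C4 carbonyl sit on adjacent carbons C8a and C4a of ring A, flanked by unsubstituted C5 and C8, with oxygens at C6 and C7. In one operation the enolate oxygen adds to the aryne and the aryl anion produced acylates itself on the neighbouring methyl ester, closing ring C. The precursors are a 2-silylaryl triflate with two identical benzyl ethers and a (Z)-3-hydroxy-2-arylacrylate. Hydrogenolysis and acidity-controlled O7-methylation finish the route.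

Key step: step 6

Remark: enol 12 is drawn as its hydrogen-bonded Z form. Its E enol and aldehyde tautomers interconvert and give the same caesium enolate, so the tautomer composition is assumed not to matter in step 6.

**Route**

Step 1
Reactants: 1 3,4-bis(benzyloxy)benzaldehyde
Product: 3 3,4-bis(benzyloxy)phenol, via aryl formate 2 (not isolated)
Conditions: mCPBA (1.3 equiv), CH2Cl2, 0 °C to rt; NaHCO3 wash; then K2CO3 (cat.), MeOH, rt
Reagents that add atoms: mCPBA (3-chloroperoxybenzoic acid), O=C(OO)c1cccc(Cl)c1
Why: Baeyer–Villiger (Dakin-type) oxidation, in which the electron-rich aryl group para to a benzyloxy substituent migrates to oxygen to give the formate, which mild methanolysis cleaves to the phenol while the benzyl ethers stay intact.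

Step 2
Reactants: 3 3,4-bis(benzyloxy)phenol
Product: 4 4,5-bis(benzyloxy)-2-bromophenol
Conditions: NBS (1.0 equiv), CH2Cl2, 0 °C
Reagents that add atoms: N-bromosuccinimide, O=C1CCC(=O)N1Br
Why: Electrophilic aromatic bromination should go to the open position ortho to the hydroxyl and para to the 3-benzyloxy group, because the other ortho position is crowded between two oxygens and the para position is blocked.

Step 3
Reactants: 4 4,5-bis(benzyloxy)-2-bromophenol
Product: 5 [4,5-bis(benzyloxy)-2-bromophenoxy]trimethylsilane
Conditions: HMDS (1.5 equiv), THF, 65 °C; evaporate, use crude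
Reagents that add atoms: hexamethyldisilazane, C[Si](C)(C)N[Si](C)(C)C
Why: O-silylation of a phenol with a silazane, driven by loss of ammonia, gives the silyl ether needed for the silyl shift of the next step.

Step 4
Reactants: 5 [4,5-bis(benzyloxy)-2-bromophenoxy]trimethylsilane
Product: 8 4,5-bis(benzyloxy)-2-(trimethylsilyl)phenyl trifluoromethanesulfonate, via aryllithium 6 (not isolated), via lithium silylphenolate 7 (not isolated)
Conditions: n-BuLi (1.1 equiv), THF, −100 °C; then Tf2O (1.2 equiv), −100 to −78 °C
Reagents that add atoms: trifluoromethanesulfonic anhydride, O=S(=O)(OS(=O)(=O)C(F)(F)F)C(F)(F)F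
Why: Bromine–lithium exchange is followed by a 1,3 O-to-C silyl shift (retro-Brook rearrangement) driven by formation of the phenolate, which is sulfonylated in the same flask; at this temperature exchange outruns any attack on the benzyl ethers.

Step 5
Reactants: 9 methyl 3,4,5-trimethoxyphenylacetate; 10 methyl formate
Product: 12 methyl (Z)-3-hydroxy-2-(3,4,5-trimethoxyphenyl)prop-2-enoate, via sodium enolate 11 (not isolated)
Conditions: NaH, HCO2Me (excess), THF, 0 °C to rt; then 1 M HCl
Reagents that add atoms: none
Why: Crossed Claisen condensation with a formate that cannot enolise is pulled forward by formation of the stabilised enolate, and acidification gives the hydrogen-bonded Z enol.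

Step 6
Reactants: 8 4,5-bis(benzyloxy)-2-(trimethylsilyl)phenyl trifluoromethanesulfonate; 12 methyl (Z)-3-hydroxy-2-(3,4,5-trimethoxyphenyl)prop-2-enoate
Product: 15 6,7-bis(benzyloxy)-3-(3,4,5-trimethoxyphenyl)-4H-chromen-4-one, via bis(benzyloxy)benzyne 13 (not isolated), via aryl caesium enol ether 14 (not isolated)
Conditions: 8 (1.3 equiv), CsF (4 equiv), THF, 65 °C
Reagents that add atoms: none
Why: Proposed new method: fluoride attacks silicon in 8 and triflate departs to give benzyne 13; the caesium enolate of 12, chelated in its Z form, adds through oxygen (O1–C8a) and the aryl caesium 14 so formed attacks the cis methyl ester (C4–C4a), expelling methoxide. The closest known reaction type is the aryne annulation of salicylate esters to xanthones, in which a phenoxide is O-arylated and the aryl anion is captured by the ester; here a vinylogous acid enol takes the place of the phenol. Ring C closes by 6-exo-trig addition–elimination at the ester carbonyl. No stereocenter is formed. The step needs O- over C-arylation, which the fully substituted, aryl-shielded carbon terminus (C-attack would build a quaternary centre), the exposed formyl-derived oxygen and the caesium counter-ion should favour, and it needs the Z enolate geometry, which chelation in THF should supply. Orientation of addition is not an issue because 13 is symmetric about its triple bond, and 15 has no acidic hydrogen left to consume more aryne.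

Step 7
Reactants: 15 6,7-bis(benzyloxy)-3-(3,4,5-trimethoxyphenyl)-4H-chromen-4-one
Product: 16 6,7-dihydroxy-3-(3,4,5-trimethoxyphenyl)-4H-chromen-4-one
Conditions: H2 (1 atm), 10% Pd/C, EtOAc/MeOH, rt; stop after uptake of 2 equiv
Reagents that add atoms: none
Why: Catalytic hydrogenolysis cleaves both benzylic C–O bonds, while the push-pull, aryl-substituted C2=C3 bond of the chromone is reduced much more slowly and the methyl ethers are inert.

Step 8
Reactants: 16 6,7-dihydroxy-3-(3,4,5-trimethoxyphenyl)-4H-chromen-4-one
Product: 17 6-hydroxy-7-methoxy-3-(3,4,5-trimethoxyphenyl)-4H-chromen-4-one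
Conditions: MeI (1.05 equiv), KHCO3 (1.2 equiv), DMF, argon, rt to 40 °C
Reagents that add atoms: iodomethane, CI
Why: Williamson etherification under acidity control: the 7-hydroxyl is para to C4a and thus a vinylogous acid of the C4 carbonyl, so hydrogencarbonate should ionise only O7 and one equivalent of iodomethane should cap it, leaving the less acidic 6-hydroxyl free.

**Compound list**

1 | 3,4-bis(benzyloxy)benzaldehyde | O=Cc1ccc(OCc2ccccc2)c(OCc2ccccc2)c1 | starting material
2 | 3,4-bis(benzyloxy)phenyl formate | O=COc1ccc(OCc2ccccc2)c(OCc2ccccc2)c1 | intermediate (not isolated)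
3 | 3,4-bis(benzyloxy)phenol | Oc1ccc(OCc2ccccc2)c(OCc2ccccc2)c1 | intermediate
4 | 4,5-bis(benzyloxy)-2-bromophenol | Oc1cc(OCc2ccccc2)c(OCc2ccccc2)cc1Br | intermediate
5 | [4,5-bis(benzyloxy)-2-bromophenoxy]trimethylsilane | C[Si](C)(C)Oc1cc(OCc2ccccc2)c(OCc2ccccc2)cc1Br | intermediate
6 | [4,5-bis(benzyloxy)-2-lithiophenoxy]trimethylsilane | C[Si](C)(C)Oc1cc(OCc2ccccc2)c(OCc2ccccc2)cc1[Li] | intermediate (not isolated)
7 | lithium 4,5-bis(benzyloxy)-2-(trimethylsilyl)phenolate | C[Si](C)(C)c1cc(OCc2ccccc2)c(OCc2ccccc2)cc1[O-].[Li+] | intermediate (not isolated)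
8 | 4,5-bis(benzyloxy)-2-(trimethylsilyl)phenyl trifluoromethanesulfonate | C[Si](C)(C)c1cc(OCc2ccccc2)c(OCc2ccccc2)cc1OS(=O)(=O)C(F)(F)F | intermediate
9 | methyl 3,4,5-trimethoxyphenylacetate | COC(=O)Cc1cc(OC)c(OC)c(OC)c1 | starting material
10 | methyl formate | COC=O | starting material
11 | sodium (Z)-3-methoxy-3-oxo-2-(3,4,5-trimethoxyphenyl)prop-1-en-1-olate | COC(=O)/C(=C\[O-])c1cc(OC)c(OC)c(OC)c1.[Na+] | intermediate (not isolated)
12 | methyl (Z)-3-hydroxy-2-(3,4,5-trimethoxyphenyl)prop-2-enoate | COC(=O)/C(=C\O)c1cc(OC)c(OC)c(OC)c1 | intermediate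
13 | 4,5-bis(benzyloxy)benzyne (1,2-didehydro-4,5-bis(benzyloxy)benzene) | C1(OCc2ccccc2)=CC#CC=C1OCc1ccccc1 | intermediate (not isolated)
14 | methyl (Z)-3-[4,5-bis(benzyloxy)-2-caesiophenoxy]-2-(3,4,5-trimethoxyphenyl)prop-2-enoate | COC(=O)/C(=C\Oc1cc(OCc2ccccc2)c(OCc2ccccc2)cc1[Cs])c1cc(OC)c(OC)c(OC)c1 | intermediate (not isolated)
15 | 6,7-bis(benzyloxy)-3-(3,4,5-trimethoxyphenyl)-4H-chromen-4-one | O=c1c(-c2cc(OC)c(OC)c(OC)c2)coc2cc(OCc3ccccc3)c(OCc3ccccc3)cc12 | intermediate
16 | 6,7-dihydroxy-3-(3,4,5-trimethoxyphenyl)-4H-chromen-4-one | O=c1c(-c2cc(OC)c(OC)c(OC)c2)coc2cc(O)c(O)cc12 | intermediate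
17 | 6-hydroxy-7-methoxy-3-(3,4,5-trimethoxyphenyl)-4H-chromen-4-one | COc1cc2occ(-c3cc(OC)c(OC)c(OC)c3)c(=O)c2cc1O | target

**Step count and risks**

Total steps: 8. Longest linear sequence: 7 (steps 1, 2, 3, 4, 6, 7, 8).

Steps most likely to fail:

1. Step 6. The enolate may be arylated at carbon and then transfer its formyl group (net insertion of the aryne into the C–C bond). The aryl anion may be protonated before it reaches the ester. Liberated methoxide may open the chromone at C2. The fallback uses known deoxybenzoin chemistry and sets out from 9. Saponification (LiOH, THF/H2O) gives 3,4,5-trimethoxyphenylacetic acid F1. Friedel–Crafts acylation of commercial benzene-1,2,4-triol with F1 in BF3·OEt2 at about 80 °C, at the position ortho to one hydroxyl and para to another, gives 1-(2,4,5-trihydroxyphenyl)-2-(3,4,5-trimethoxyphenyl)ethan-1-one F2. One-carbon ring closure with DMF, BF3·OEt2 and MsCl then gives the diol, so the fallback comes back to the route at 16, just before step 8.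

2. Step 8. Methylation may occur at O6 or at both oxygens, and the catechol may be oxidised by air under base. The fallback fixes the methyl group before ring A is joined. It sets out from 9, which is saponified as above to 3,4,5-trimethoxyphenylacetic acid F1. Acylation of commercial 2-methoxybenzene-1,4-diol with F1 in BF3·OEt2 should go para to the methoxy group and ortho to a hydroxyl, giving 1-(2,5-dihydroxy-4-methoxyphenyl)-2-(3,4,5-trimethoxyphenyl)ethan-1-one F3. Ring closure with DMF, BF3·OEt2 and MsCl forms the chromone with the 6-hydroxy-7-methoxy pattern already in place, so the fallback comes back to the route at 17.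

3. Step 7. The C2=C3 bond may be over-reduced to the isoflavanone, or the reaction may stall after loss of one benzyl group. The fallback replaces reduction by Lewis-acid cleavage. It sets out from 15, which is treated with BCl3 and pentamethylbenzene as benzyl-cation scavenger in CH2Cl2 at −78 °C. At this temperature the methyl ethers should survive. It comes back to the route at 16 and makes no new compound.

**Further compounds**

F1 | step 6 | 3,4,5-trimethoxyphenylacetic acid | OC(=O)Cc1cc(OC)c(OC)c(OC)c1
F2 | step 6 | 1-(2,4,5-trihydroxyphenyl)-2-(3,4,5-trimethoxyphenyl)ethan-1-one | O=C(Cc1cc(OC)c(OC)c(OC)c1)c1cc(O)c(O)cc1O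
F3 | step 8 | 1-(2,5-dihydroxy-4-methoxyphenyl)-2-(3,4,5-trimethoxyphenyl)ethan-1-one | O=C(Cc1cc(OC)c(OC)c(OC)c1)c1cc(O)c(OC)cc1O
F0 | step 7 | none | none
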